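The benzene ring of Gentiside J (C1 bears the docosyl ester, C2 and C3 the hydroxyls, C4–C6 are CH) is cut at C2–C3 and C3–C4. The key step exploits the fact that C3 is a phenolic carbon flanked by oxygenated C2 and by C4–H: C3 and its oxygen are brought in as carbon monoxide. One palladium-catalysed carbonylative benzannulation forges both bonds, closes the only ring and sets the full 1,2,3-pattern, so no aromatic ring is ever functionalised. Its precursor is the acyclic chain AcO–C4H2–C5H=C6H–C1(CO2C22H45)=C2H–OMe, a primary allylic acetate joined through an E alkene to a β-methoxyacrylate, assembled by cross-coupling.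

Key step: step 5

Remark: the labels C1–C6 of the target ring are kept for the same carbons in all acyclic intermediates, and (E)-3-(tributylstannyl)prop-2-en-1-ol is taken to be a purchased reagent.

Step 1
Reactants: 1 methyl (E)-3-methoxyacrylate; 2 1-docosanol
Product: 3 docosyl (E)-3-methoxyacrylate
Conditions: 1 (3 equiv), Bu2SnO (5 mol%), toluene, reflux, MeOH removed over 4 Å MS (Soxhlet)
Reagents that add atoms: none
Why: Tin-catalysed transesterification under neutral conditions exchanges only the acyl–oxygen partner, as in the preparation of long-chain acrylates from methyl acrylate, so the β-methoxy group and the E geometry should stay untouched while removal of methanol drives the equilibrium.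

Step 2
Reactants: 3 docosyl (E)-3-methoxyacrylate
Product: 5 docosyl (Z)-2-bromo-3-methoxyacrylate, via docosyl 2,3-dibromo-3-methoxypropanoate 4 (not isolated)
Conditions: Br2 (1.05 equiv), CH2Cl2, 0 °C; then NEt3 (1.5 equiv), 0 °C to rt
Reagents that add atoms: bromine, BrBr
Why: Bromination–dehydrobromination: the electron-rich enol ether adds Br2 to give dibromide 4, and NEt3 then removes the acidic C1–H together with the bromide of the α-bromo ether at C2, which should give the Z isomer (Br cis to OMe, ester trans to OMe) as is established for the methyl ester.

Step 3
Reactants: 5 docosyl (Z)-2-bromo-3-methoxyacrylate; 6 (E)-3-(tributylstannyl)prop-2-en-1-ol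
Product: 7 docosyl (2E,3E)-5-hydroxy-2-(methoxymethylidene)pent-3-enoate
Conditions: Pd(PPh3)4 (5 mol%), CuI (10 mol%), CsF (2 equiv), DMF/THF, 45 °C
Reagents that add atoms: none
Why: Stille coupling: oxidative addition of zerovalent palladium into the C1–Br bond and copper- and fluoride-assisted transmetalation from tin proceed with retention at both alkenes, so the C6–C1 bond should form with C5=C6 E and with the new chain cis to OMe (2E by the priority rules), the free hydroxyl being inert to the catalyst.

Step 4
Reactants: 7 docosyl (2E,3E)-5-hydroxy-2-(methoxymethylidene)pent-3-enoate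
Product: 8 docosyl (2E,3E)-5-acetoxy-2-(methoxymethylidene)pent-3-enoate
Conditions: Ac2O (1.5 equiv), pyridine, DMAP (cat.), CH2Cl2, 0 °C; chromatography on NEt3-deactivated silica
Reagents that add atoms: acetic anhydride, CC(=O)OC(C)=O
Why: DMAP-catalysed O-acetylation of the primary allylic alcohol under basic conditions, placed after the cross-coupling so that the ionisable allylic acetate first meets zerovalent palladium in the key step.

Step 5
Reactants: 8 docosyl (2E,3E)-5-acetoxy-2-(methoxymethylidene)pent-3-enoate; 9 carbon monoxide
Product: 13 docosyl 3-acetoxy-2-methoxybenzoate, via dienylketene 10 (not isolated), via cyclohexadienone 11 (not isolated), via docosyl 3-hydroxy-2-methoxybenzoate 12 (not isolated)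
Conditions: PdCl2(PPh3)2 (5 mol%), CO (50 atm), Ac2O (2 equiv), NEt3 (2 equiv), toluene (0.05 M), 140 °C
Reagents that add atoms: acetic anhydride, CC(=O)OC(C)=O
Why: PdCl2(PPh3)2 is reduced in the flask to zerovalent palladium, which adds oxidatively into the C4–OAc bond; the η3-allylpalladium acetate so formed interconverts its syn and anti forms through η1 species, so that C5=C6 can become Z, and migratory insertion of CO at the CH2 terminus C4 creates the C3–C4 bond. NEt3 then deprotonates the acylpalladium at C4, the metal is expelled and dienylketene 10 remains, whose C3=C4–C5=C6–C1=C2 triene closes by thermal disrotatory 6π electrocyclisation, a six-membered all-carbon ring closure that forms C2–C3 and gives cyclohexadienone 11. Proton transfer from C2 to oxygen aromatises 11 to phenol 12, which Ac2O caps at once so that it cannot add to the ketene or to the acylpalladium. The nearest precedent in type is the cyclocarbonylation of 2,4-pentadienyl acetates, which palladium–phosphine catalysts convert into phenyl acetates under CO pressure when Ac2O and a tertiary amine are present; here the diene additionally carries an ester on C1 and an enol ether at C2. No stereocentre is created, since C2 is tetrahedral only in the transient dienone 11. The step needs carbonylation at C4 and not at C6 or C2, and ring closure at C2: C4 is the sole unsubstituted allyl terminus and acylation there keeps the β-methoxyacrylate conjugation intact, while C2 is the one diene terminus that the ketene carbon can reach through a six-membered transition state, and the substituent-free sp carbon of the ketene leaves room for the inward methoxy group, as the ready closure of dienylketenes onto fully substituted termini to 6,6-disubstituted cyclohexadienones shows.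

Step 6
Reactants: 13 docosyl 3-acetoxy-2-methoxybenzoate
Product: 12 docosyl 3-hydroxy-2-methoxybenzoate
Conditions: pyrrolidine (2 equiv), THF, 0 °C to rt
Reagents that add atoms: none
Why: Aminolysis of an aryl ester: the phenoxide is a far better leaving group than docosanolate, so pyrrolidine should take the acetyl group as 1-acetylpyrrolidine and leave the alkyl benzoate alone, and without an alcohol solvent the docosyl ester cannot be transesterified.

Step 7
Reactants: 12 docosyl 3-hydroxy-2-methoxybenzoate
Product: 14 Gentiside J (docosyl 2,3-dihydroxybenzoate)
Conditions: BCl3 (3 equiv, 1 M in CH2Cl2), CH2Cl2, −78 to 0 °C; then H2O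
Reagents that add atoms: none
Why: Chelation-assisted Lewis-acid ether cleavage: BCl3 binds the C3 phenoxide and the ester carbonyl, which holds boron against the C2 methoxy oxygen so that chloride removes the methyl group by SN2, the primary alkyl ester should survive at 0 °C, and the catechol is released on acidic aqueous hydrolysis, where it is not prone to air oxidation.

Compound list
1 | methyl (E)-3-methoxyacrylate | CO/C=C/C(=O)OC | starting material
2 | 1-docosanol | CCCCCCCCCCCCCCCCCCCCCCO | starting material
3 | docosyl (E)-3-methoxyacrylate | CCCCCCCCCCCCCCCCCCCCCCOC(=O)/C=C/OC | intermediate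
4 | docosyl 2,3-dibromo-3-methoxypropanoate (racemic, relative configuration of no consequence) | CCCCCCCCCCCCCCCCCCCCCCOC(=O)C(Br)C(Br)OC | intermediate (not isolated)
5 | docosyl (Z)-2-bromo-3-methoxyacrylate | CCCCCCCCCCCCCCCCCCCCCCOC(=O)/C(Br)=C/OC | intermediate
6 | (E)-3-(tributylstannyl)prop-2-en-1-ol | CCCC[Sn](CCCC)(CCCC)/C=C/CO | starting material
7 | docosyl (2E,3E)-5-hydroxy-2-(methoxymethylidene)pent-3-enoate | CCCCCCCCCCCCCCCCCCCCCCOC(=O)/C(=C/OC)/C=C/CO | intermediate
8 | docosyl (2E,3E)-5-acetoxy-2-(methoxymethylidene)pent-3-enoate | CCCCCCCCCCCCCCCCCCCCCCOC(=O)/C(=C/OC)/C=C/COC(C)=O | intermediate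
9 | carbon monoxide | [C-]#[O+] | starting material
10 | docosyl (2E,3Z)-2-(methoxymethylidene)-6-oxohexa-3,5-dienoate (dienylketene) | CCCCCCCCCCCCCCCCCCCCCCOC(=O)/C(=C/OC)/C=C\C=C=O | intermediate (not isolated)
11 | docosyl 6-methoxy-5-oxocyclohexa-1,3-diene-1-carboxylate (cyclohexadienone, racemic) | CCCCCCCCCCCCCCCCCCCCCCOC(=O)C1=CC=CC(=O)C1OC | intermediate (not isolated)
12 | docosyl 3-hydroxy-2-methoxybenzoate | CCCCCCCCCCCCCCCCCCCCCCOC(=O)c1cccc(O)c1OC | intermediate (not isolated in step 5, isolated in step 6)
13 | docosyl 3-acetoxy-2-methoxybenzoate | CCCCCCCCCCCCCCCCCCCCCCOC(=O)c1cccc(OC(C)=O)c1OC | intermediate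
14 | Gentiside J (docosyl 2,3-dihydroxybenzoate) | CCCCCCCCCCCCCCCCCCCCCCOC(=O)c1cccc(O)c1O | target

Total step count: 7
Longest linear sequence: 7 steps (1 to 14; compounds 2, 6 and 9 are purchased)

Steps most likely to fail

1. Step 5. The allylpalladium may be drained before carbonylation, by hydride transfer from the amine or by oligomerisation of the push–pull diene at 140 °C. CO insertion may also be too slow on an allyl unit made electron-poor by the ester. Fallback (arene chemistry, giving up ring construction): setting out from 1-docosanol 2, esterification with purchased 2,3-dimethoxybenzoic acid (EDC·HCl, DMAP, CH2Cl2, rt) should give docosyl 2,3-dimethoxybenzoate F1. BBr3 (3 equiv, CH2Cl2, −78 to 0 °C, aqueous work-up) should then cleave both aryl methyl ethers while sparing the primary alkyl ester, coming back to the route at target 14.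

2. Step 3. Transmetalation from tin to the donor-substituted alkenylpalladium bromide may be slow, so that protodestannylation or homocoupling of the stannane takes over and the enol ether geometry is partly scrambled. Fallback: setting out from 5, Suzuki–Miyaura coupling with purchased (E)-3-(tert-butyldimethylsilyloxy)prop-1-enylboronic acid pinacol ester (PdCl2(dppf), K3PO4, THF/H2O, 50 °C) should give docosyl (2E,3E)-5-(tert-butyldimethylsilyloxy)-2-(methoxymethylidene)pent-3-enoate F2. Buffered fluoride (TBAF, AcOH, THF, 0 °C) then frees the alcohol and returns to the route at 7.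

3. Step 1. Addition–elimination of docosanol at the β-carbon may exchange the enol ether alkoxy group in competition with acyl exchange, or the equilibrium may stall. Fallback: setting out from 2, Fischer esterification with propiolic acid (TsOH cat., toluene, Dean–Stark) should give docosyl propiolate F3. Amine-catalysed conjugate addition of methanol (MeOH, N-methylmorpholine cat., CH2Cl2, rt) should then give the E enol ether and return to the route at 3.

Further compounds
F1 | step 5 | docosyl 2,3-dimethoxybenzoate | CCCCCCCCCCCCCCCCCCCCCCOC(=O)c1cccc(OC)c1OC
F2 | step 3 | docosyl (2E,3E)-5-(tert-butyldimethylsilyloxy)-2-(methoxymethylidene)pent-3-enoate | CCCCCCCCCCCCCCCCCCCCCCOC(=O)/C(=C/OC)/C=C/CO[Si](C)(C)C(C)(C)C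
F3 | step 1 | docosyl propiolate | CCCCCCCCCCCCCCCCCCCCCCOC(=O)C#C
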